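Monday's run and delta stand at the same temperature with the same reagent; they differ in the substrate charged, and delta also has a stated end time.

all flasks: reagent 0.323 M

|  | substrate | temperature | remark | time |
|---|---|---|---|---|
| Monday's | 0.51 M | 60 °C | run made earlier |  |
| delta | 0.34 M | 60 °C |  | 12 min |
| beta | 0.34 M |  | at 60 °C until 8.0 min, from then on at 120 °C | 12 min |
| alpha | 0.34 M | 120 °C |  | 12 min |
| gamma | 0.34 M | 90 °C |  | 12 min |

Monday's run (percent of the substrate charged): time / min: target / % = 0.200: 9.0; 0.333: 14.1; 0.667: 22.6; 1.33: 31.3; 2.50: 40.3

(standard deviation of a reading: 0.5 percentage points)

- steps thought possible: target <-> isomer of the product; substrate + reagent -> target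
- the earlier runs do not show what temperature does; that part of a forecast is a guess

- the flask with the highest amount of target, in percent of the substrate charged ("all alike" if they lie within 1.5 percentage points) (delta / beta / alpha / gamma / all alike)
- final target, as a percentage of the substrate charged, in delta
- final target, as a percentage of the substrate charged, in beta
- final target, as a percentage of the substrate charged, in alpha
- final target, as a percentage of the substrate charged, in gamma

Follow one molecule of substrate. At its first fork it either meets a reagent or stays substrate, and substrate and reagent go one to one. Monday's run charged reagent for 63.3% of its substrate, delta for 95.0%. This share, reagent charged divided by substrate charged, is the reagent ceiling: where reagent is the smaller charge (the limiting reagent), it is the part of the substrate that can become product.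

Monday's last reading, 40.3% at 2.50 min, stands below that run's ceiling, at 63.7% of it, with any isomer uncounted. Delta spreads the same reagent over less substrate, so each part of reagent spent counts 1.50 times as much in percent of the substrate charged, and delta's ceiling lies higher than Monday's.

At the second fork, product stands as target or as isomer, so target lies below the ceiling by the isomer and by the reagent still unspent. The runs so far show a single temperature, so what heat does at either fork is a guess. The reckoning here commits to a bound: each flask asked about ends with target under 95.0%.

The forecast gives 63.5% for delta, 67% for beta, 67.5% for alpha and 67% for gamma, names alpha as highest, and says “The temperature effect is a guess”.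

The flasks give 67.5% in delta, 89.1% in beta, 92.2% in alpha and 86.5% in gamma, so alpha stands highest.

    target ⇌ isomer of the product (K = 0.160, k = 0.0780 /min, Ea = 107 kJ/mol, ΔH = −62.0 kJ/mol)
    substrate + reagent → target, rate k2*[substrate]*[reagent]^1.5 (k = 3.10 /M^1.5/min, Ea = 45.0 kJ/mol)
    (constants at 60 °C)

Target in each of these flasks lies under the ceiling; target and isomer together make 92.7% in alpha and 77.9% in delta. In delta at 12.0 min, target is still made 5.11 times faster than it is used up, each step taken net, while the exchange with the isomer, by that step alone and both ways together, has a relaxation half-life of 1.23 min, short against the 12 min of the run. A neighbour of delta with 1.4 M of substrate has a ceiling of 23.1%. That flask ends with 19.8% target and 3.15% isomer, together 22.9%, with 0.626% of its reagent left.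

(The numbers in the tables stem from a simulated flask on assumed constants; noise was put on by code.)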